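**Retrosynthetic overview**
- The strategy rests on ring B (C5–C10). C7 carries a β-isopropenyl group trans to the α-oxygen on C8, which is the homoallylic-alcohol retron of a carbonyl-ene reaction. Cutting C7–C8 leads to the ring-A ketoaldehyde 21, with a prenyl group on C5 and a glyoxyloyl group on C10.
- After ring closure, hydride attack on the convex face of the C9 ketone gives the 9α-alcohol. Both hydroxyls are then tigloylated and the C2 ketal is removed.
- Ketoaldehyde 21 comes from methyl ketone 18, which comes from a vinyl group. The vinyl group is added by copper catalysis to C10 of enone 13, anti to both methyl groups, and this sets 10βH.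
- Enone 13 comes from enone 9 by 1,3-carbonyl transposition. Enone 9 comes from 2-methylcyclohexenone by asymmetric methyl addition (C4) and enolate prenylation (C5).
- Ring order: ring A is bought with 1, and ring B is closed in step 12.

Key step: step 12

Assumption: eremophilane numbering is used (ring A = C1–C5 and C10; ring B = C5–C10; C14 on C5; C15 on C4; β is the face of C14). The sense of induction of the ligands in steps 1 and 12 is assigned from the accepted cyclohexenone and glyoxylate models, and both ligands are sold in both enantiomeric forms.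

**Step 1**
Reactants: 1 2-methylcyclohex-2-en-1-one; 2 trimethylaluminium
Product: 4 (S)-[(2,3-dimethylcyclohex-1-en-1-yl)oxy]trimethylsilane, via dimethylaluminium enolate 3 (not isolated)
Conditions: Me3Al, CuTC (2 mol %), (S,R,R)-BINOL bis(1-phenylethyl)amine phosphoramidite (4 mol %), Et2O, −30 °C; then TMSCl, THF, −30 °C → rt
Reagents that add atoms: trimethylaluminium C[Al](C)C; chlorotrimethylsilane C[Si](C)(C)Cl
Why: This is a copper-catalysed asymmetric conjugate addition, known for 2-substituted cyclic enones, in which the ligand-bound methylcopper species selects the enone face and sets C4 (S), and silylation stores the regiodefined tetrasubstituted enolate.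

**Step 2**
Reactants: 4 silyl enol ether; 5 prenyl bromide
Product: 7 (2R,3S)-2,3-dimethyl-2-(3-methylbut-2-en-1-yl)cyclohexan-1-one, via lithium enolate 6 (not isolated)
Conditions: MeLi, THF, 0 °C → rt; then DMPU, prenyl bromide, −78 → 0 °C
Reagents that add atoms: prenyl bromide CC(C)=CCBr
Why: MeLi releases the lithium enolate in the Stork manner for C-alkylation, and because A(1,2) strain with the C5 methyl pushes the C4 methyl axial, the bromide attacks axially from the opposite face and quaternary C5 forms with prenyl trans to C15 (cis-dimethyl array).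

**Step 3**
Reactants: 7 ketone
Product: 9 (5S,6R)-5,6-dimethyl-6-(3-methylbut-2-en-1-yl)cyclohex-2-en-1-one, via lithium enolate 8 (not isolated)
Conditions: LDA, THF, −78 °C; then N-tert-butylbenzenesulfinimidoyl chloride, −78 °C
Reagents that add atoms: none
Why: In this Mukaiyama dehydrogenation only C1 bears α-hydrogens and the S-bound adduct undergoes syn elimination at low temperature, which avoids Pd(II) that could draw the prenyl alkene into a cycloalkenylation.

**Step 4**
Reactants: 9 enone
Product: 10 (1S,3R,4S,6S)-3,4-dimethyl-3-(3-methylbut-2-en-1-yl)-7-oxabicyclo[4.1.0]heptan-2-one (oxirane on the face opposite to both methyls)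
Conditions: 30 % H2O2, NaOH (cat.), MeOH, 0 °C
Reagents that add atoms: hydrogen peroxide OO
Why: Weitz–Scheffer nucleophilic epoxidation touches only the electron-poor alkene, and axial attack at C2 anti to C15 should favour the α-oxirane, whose configuration is erased in step 6.

**Step 5**
Reactants: 10 epoxy ketone
Product: 12 (1S,4R,5S)-4,5-dimethyl-4-(3-methylbut-2-en-1-yl)cyclohex-2-en-1-ol, via epoxy hydrazone 11 (not isolated)
Conditions: N2H4·H2O, AcOH (cat.), MeOH, 0 °C → rt
Reagents that add atoms: none
Why: In the Wharton transposition the hydrazone opens the oxirane to a vinyl diazene, which loses N2, leaving H on C10, the alkene at C1=C10 and the oxygen on C2.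

**Step 6**
Reactants: 12 allylic alcohol
Product: 13 (4R,5S)-4,5-dimethyl-4-(3-methylbut-2-en-1-yl)cyclohex-2-en-1-one
Conditions: MnO2, CH2Cl2, rt
Reagents that add atoms: none
Why: MnO2 oxidises the allylic alcohol chemoselectively and leaves the prenyl alkene and both stereocentres untouched.

**Step 7**
Reactants: 13 enone; 14 vinylmagnesium bromide
Product: 16 (3R,4R,5S)-3-ethenyl-4,5-dimethyl-4-(3-methylbut-2-en-1-yl)cyclohexan-1-one, via trimethylsilyl enol ether 15 (not isolated)
Conditions: CH2=CHMgBr, CuBr·SMe2 (20 mol %), TMSCl, DMPU, THF, −78 → −40 °C; then 1 M HCl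
Reagents that add atoms: vinylmagnesium bromide C=C[Mg]Br
Why: In this TMSCl-accelerated copper-catalysed 1,4-addition the half-chair has C15 pseudo-equatorial and C14 pseudo-axial, so the vinyl group attacks C10 axially from the α face, anti to both methyls, and sets 10βH kinetically, whereas delivering hydride to a C10-substituted enone would be expected to give the opposite epimer.

**Step 8**
Reactants: 16 vinyl ketone
Product: 17 (7R,8R,9S)-7-ethenyl-8,9-dimethyl-8-(3-methylbut-2-en-1-yl)-1,4-dioxaspiro[4.5]decane
Conditions: ethylene glycol, PPTS (cat.), benzene, Dean–Stark, reflux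
Reagents that add atoms: ethylene glycol OCCO
Why: This is an acid-catalysed ketalisation with azeotropic removal of water, and it cannot epimerise anything because no stereocentre lies α to the carbonyl.

**Step 9**
Reactants: 17 vinyl ketal
Product: 18 1-[(7S,8R,9S)-8,9-dimethyl-8-(3-methylbut-2-en-1-yl)-1,4-dioxaspiro[4.5]decan-7-yl]ethan-1-one
Conditions: PdCl2 (10 mol %), Cu(OAc)2·H2O (20 mol %), O2 (1 atm), DMA/H2O 7:1, rt
Reagents that add atoms: water O
Why: Tsuji–Wacker oxidation proceeds by Markovnikov hydroxypalladation of the monosubstituted alkene only, the trisubstituted prenyl alkene is inert, and the acetate co-catalyst keeps the medium mild enough for the ketal and for C10.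

**Step 10**
Reactants: 18 methyl ketone
Product: 20 2-hydroxy-1-[(7S,8R,9S)-8,9-dimethyl-8-(3-methylbut-2-en-1-yl)-1,4-dioxaspiro[4.5]decan-7-yl]ethan-1-one, via potassium enolate 19 (not isolated)
Conditions: KHMDS, THF, −78 °C; (camphorsulfonyl)oxaziridine, −78 °C; AcOH quench at −78 °C
Reagents that add atoms: (camphorsulfonyl)oxaziridine CC1(C)C2CCC13CS(=O)(=O)N4OC34C2
Why: In this Davis oxidation kinetic deprotonation occurs at the methyl group and not at the hindered tertiary C10–H, the oxaziridine transfers oxygen to the enolate without touching the alkene, and its hindered imine by-product does not trap the primary enolate.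

**Step 11**
Reactants: 20 hydroxymethyl ketone
Product: 21 2-[(7S,8R,9S)-8,9-dimethyl-8-(3-methylbut-2-en-1-yl)-1,4-dioxaspiro[4.5]decan-7-yl]-2-oxoacetaldehyde (ring-A prenyl ketoaldehyde, C2 ketal)
Conditions: Dess–Martin periodinane, CH2Cl2, 0 °C; dilute with pentane, filter, dry azeotropically with toluene, use at once
Reagents that add atoms: none
Why: Dess–Martin oxidation of the primary α-ketol runs under base-free conditions that spare C10, and the non-aqueous work-up keeps the glyoxal unhydrated.

**Step 12**
Reactants: 21 ketoaldehyde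
Product: 22 2,2-ethylenedioxy-8α-hydroxy-10βH-eremophil-11-en-9-one (7β-isopropenyl, cis-decalin)
Conditions: [Cu((R,R)-t-Bu-box)](SbF6)2 (10–20 mol %), CH2Cl2 (0.01 M), −78 → −20 °C
Reagents that add atoms: none
Why: The s-cis O=C9–C8=O unit binds the square-planar Cu(II) dication through both oxygens and activates the aldehyde carbon C8, so C7 of the prenyl alkene bonds to C8 while a hydrogen of a C11 methyl passes to O8 in a concerted, asynchronous six-centre array, and the π bond moves outward to become the isopropenyl group. The closest known reactions are the Lewis-acid cyclisation of citronellal-type aldehydes to trans isopulegol-type products and the Cu(II)–bis(oxazoline) ene reactions of glyoxylates and α-keto esters, both inter- and intramolecular. Ring B (C5–C6–C7–C8–C9–C10) closes in the type I mode through a chair, exo with respect to both π bonds, so O8 and C11 stay outside the ring. C8 is set by the chelate, which holds O8 eclipsed with O9 and hence equatorial, and by the ligand, whose tert-butyl groups should leave the Re face of C8 open, while C7 follows because hydrogen transfer to an equatorial O8 requires the isopropylidene unit to be equatorial as well, giving the trans 7β,8α pair. Of the two chair–chair arrays, the one with C15 equatorial on ring A puts only C4 axial on the forming ring, whereas the other puts both C14 and C1 axial, so this small substrate preference and the catalyst preference act in the same direction. The step needs aldehyde-over-ketone selectivity, which is secured by the hindered C9 carbonyl next to C10/C5 and by the less favourable five-membered alternative, and it needs an intact C10, which is secured by base-free catalysis at low temperature.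

**Step 13**
Reactants: 22 ketol
Product: 23 2,2-ethylenedioxy-10βH-eremophil-11-ene-8α,9α-diol
Conditions: L-Selectride (3 equiv), THF, −78 °C; then aq NaOH/H2O2, 0 °C
Reagents that add atoms: none
Why: In the cis-decalin C4 stands axial on the α face of ring B, 1,3 to C9, so the bulky borohydride attacks equatorially from the convex β face and gives the axial 9α-alcohol, cis to O8.

**Step 14**
Reactants: 23 diol; 24 tiglic acid
Product: 26 2,2-ethylenedioxy-8α,9α-bis(tigloyloxy)-10βH-eremophil-11-ene, via mixed Yamaguchi anhydride 25 (not isolated)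
Conditions: tiglic acid (excess), 2,4,6-trichlorobenzoyl chloride, Et3N, toluene, rt; then 23, DMAP, 80 °C
Reagents that add atoms: tiglic acid C/C=C(\C)C(=O)O
Why: In the Yamaguchi esterification DMAP attacks the less hindered tigloyl carbonyl of the mixed anhydride, the resulting acylpyridinium salt acylates hindered secondary alcohols, and the (E)-alkene is the stable isomer and is retained.

**Step 15**
Reactants: 26 bis-tiglate ketal
Product: 27 8α,9α-bis(tigloyloxy)-10βH-eremophil-11-en-2-one (CNP0249036.2)
Conditions: 1 M HCl, THF, rt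
Reagents that add atoms: water O
Why: Mild acid hydrolyses the strained dioxolane, the esters and the isopropenyl group tolerate these conditions, and no stereocentre lies α to the liberated C2 ketone.

**Compound list**

| No. | Name | SMILES | Role |
|---|---|---|---|
| 1 | 2-methylcyclohex-2-en-1-one | CC1=CCCCC1=O | starting material |
| 2 | trimethylaluminium | C[Al](C)C | starting material |
| 3 | dimethylaluminium (S)-2,3-dimethylcyclohex-1-en-1-olate | C[C@H]1CCCC(O[Al](C)C)=C1C | intermediate |
| 4 | (S)-[(2,3-dimethylcyclohex-1-en-1-yl)oxy]trimethylsilane | C[C@H]1CCCC(O[Si](C)(C)C)=C1C | intermediate |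
| 5 | prenyl bromide | CC(C)=CCBr | starting material |
| 6 | lithium (S)-2,3-dimethylcyclohex-1-en-1-olate | C[C@H]1CCCC([O-])=C1C.[Li+] | intermediate |
| 7 | (2R,3S)-2,3-dimethyl-2-(3-methylbut-2-en-1-yl)cyclohexan-1-one | CC(C)=CC[C@@]1(C)C(=O)CCC[C@@H]1C | intermediate |
| 8 | lithium (5S,6R)-5,6-dimethyl-6-prenylcyclohex-1-en-1-olate | CC(C)=CC[C@@]1(C)C([O-])=CCC[C@@H]1C.[Li+] | intermediate |
| 9 | (5S,6R)-5,6-dimethyl-6-(3-methylbut-2-en-1-yl)cyclohex-2-en-1-one | CC(C)=CC[C@@]1(C)C(=O)C=CC[C@@H]1C | intermediate |
| 10 | (1S,3R,4S,6S)-3,4-dimethyl-3-prenyl-7-oxabicyclo[4.1.0]heptan-2-one | CC(C)=CC[C@@]1(C)C(=O)[C@H]2O[C@H]2C[C@@H]1C | intermediate |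
| 11 | hydrazone of 10 | CC(C)=CC[C@@]1(C)C(=NN)[C@H]2O[C@H]2C[C@@H]1C | intermediate |
| 12 | (1S,4R,5S)-4,5-dimethyl-4-prenylcyclohex-2-en-1-ol | CC(C)=CC[C@@]1(C)C=C[C@@H](O)C[C@@H]1C | intermediate |
| 13 | (4R,5S)-4,5-dimethyl-4-prenylcyclohex-2-en-1-one | CC(C)=CC[C@@]1(C)C=CC(=O)C[C@@H]1C | intermediate |
| 14 | vinylmagnesium bromide | C=C[Mg]Br | starting material |
| 15 | C2 trimethylsilyl enol ether of 16 | CC(C)=CC[C@@]1(C)[C@H](C=C(O[Si](C)(C)C)C[C@@H]1C)C=C | intermediate |
| 16 | (3R,4R,5S)-3-ethenyl-4,5-dimethyl-4-prenylcyclohexan-1-one | CC(C)=CC[C@@]1(C)[C@H](CC(=O)C[C@@H]1C)C=C | intermediate |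
| 17 | (7R,8R,9S)-7-ethenyl-8,9-dimethyl-8-prenyl-1,4-dioxaspiro[4.5]decane | CC(C)=CC[C@@]1(C)[C@H](CC2(OCCO2)C[C@@H]1C)C=C | intermediate |
| 18 | C10 acetyl ketal (7S,8R,9S) | CC(C)=CC[C@@]1(C)[C@H](CC2(OCCO2)C[C@@H]1C)C(C)=O | intermediate |
| 19 | potassium enolate of 18 (terminal) | CC(C)=CC[C@@]1(C)[C@H](CC2(OCCO2)C[C@@H]1C)C(=C)[O-].[K+] | intermediate |
| 20 | C10 hydroxyacetyl ketal (7S,8R,9S) | CC(C)=CC[C@@]1(C)[C@H](CC2(OCCO2)C[C@@H]1C)C(=O)CO | intermediate |
| 21 | ring-A prenyl ketoaldehyde, C2 ketal | CC(C)=CC[C@@]1(C)[C@H](CC2(OCCO2)C[C@@H]1C)C(=O)C=O | intermediate |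
| 22 | 2,2-ethylenedioxy-8α-hydroxy-10βH-eremophil-11-en-9-one | C=C(C)[C@H]1C[C@@]2(C)[C@H](CC3(OCCO3)C[C@@H]2C)C(=O)[C@@H]1O | intermediate |
| 23 | 2,2-ethylenedioxy-10βH-eremophil-11-ene-8α,9α-diol | C=C(C)[C@H]1C[C@@]2(C)[C@H](CC3(OCCO3)C[C@@H]2C)[C@H](O)[C@@H]1O | intermediate |
| 24 | tiglic acid | C/C=C(\C)C(=O)O | starting material |
| 25 | tiglic 2,4,6-trichlorobenzoic anhydride | C/C=C(\C)C(=O)OC(=O)c1c(Cl)cc(Cl)cc1Cl | intermediate |
| 26 | 2,2-ethylenedioxy-8α,9α-bis(tigloyloxy)-10βH-eremophil-11-ene | C=C(C)[C@H]1C[C@@]2(C)[C@H](CC3(OCCO3)C[C@@H]2C)[C@H](OC(=O)/C(C)=C/C)[C@@H]1OC(=O)/C(C)=C/C | intermediate |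
| 27 | 8α,9α-bis(tigloyloxy)-10βH-eremophil-11-en-2-one | C=C(C)[C@H]1C[C@@]2(C)[C@H](CC(=O)C[C@@H]2C)[C@H](OC(=O)/C(C)=C/C)[C@@H]1OC(=O)/C(C)=C/C | target |

Total step count: 15. Longest linear sequence: 15 steps, from 1.

**Steps most likely to fail**

**Step 12.**
- What may go wrong: the two chair–chair arrays may be poorly discriminated, which would cost facial selectivity at C8 and C7. The chelated dicarbonyl may enolise toward C10 and erode the ring-fusion configuration. Hydration of the glyoxal may slow the catalyst.
- Fallback: it sets out from 20 and comes back at 22, and it makes the same C7–C8 bond by allyl-metal addition instead of a hydrogen shift.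
- Ene-type chlorination of the prenyl group of 20 (NCS, cat. PhSeCl, CH2Cl2) should give the rearranged allylic chloride hydroxy ketone F1.
- Dess–Martin oxidation should then give the allylic chloride ketoaldehyde F2.
- Indium powder with NaI in THF/H2O at high dilution should convert the chloride into the primary allylindium species. This adds to the aldehyde through its γ-carbon C7 in a closed chair, restores the isopropenyl group and gives 22.
- The neutral aqueous medium accepts the hydrate and does not enolise C10.

**Step 5.**
- What may go wrong: condensation at the hindered C10 carbonyl, which is flanked by quaternary C5, may be slow. Hydrazine could then open the oxirane at C2 first and divert the material into pyrazoline formation.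
- Fallback: it sets out from 10 and comes back at 12 by radical fragmentation of the oxirane.
- NaBH4 in MeOH should give the epoxy alcohol F3, whose carbinol configuration is irrelevant.
- 1,1'-Thiocarbonyldiimidazole with DMAP in hot dichloroethane should give the imidazolylthiocarbonate F4.
- Bu3SnH/AIBN in refluxing benzene should generate the C10 radical. This opens the adjacent C1–O bond, and hydrogen abstraction by the alkoxy radical gives 12.

**Step 14.**
- What may go wrong: acylation may stall at the mono-ester stage, because the 9α-hydroxyl is axial, sits on the concave face and is syn-axial to C4.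
- Fallback: it sets out from 23 and comes back at 26 by acylating with a smaller, far more electrophilic reagent and building the alkene afterwards.
- 2-Bromopropanoyl bromide and pyridine in CH2Cl2 should give the bis(2-bromopropanoate) F5.
- PPh3 in warm acetonitrile should give the bis(phosphonium bromide) F6.
- Aqueous NaOH should give the stabilised bis-ylide F7.
- A Wittig reaction with acetaldehyde in CH2Cl2 should deliver both (E)-2-methylbut-2-enoates of 26.

**Further compounds**
F1 | step 12 | 1-[(7S,8R,9S)-8-(2-chloro-3-methylbut-3-en-1-yl)-8,9-dimethyl-1,4-dioxaspiro[4.5]decan-7-yl]-2-hydroxyethan-1-one (both chloride epimers) | C=C(C)C(Cl)C[C@@]1(C)[C@H](CC2(OCCO2)C[C@@H]1C)C(=O)CO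
F2 | step 12 | 2-[(7S,8R,9S)-8-(2-chloro-3-methylbut-3-en-1-yl)-8,9-dimethyl-1,4-dioxaspiro[4.5]decan-7-yl]-2-oxoacetaldehyde | C=C(C)C(Cl)C[C@@]1(C)[C@H](CC2(OCCO2)C[C@@H]1C)C(=O)C=O
F3 | step 5 | 3,4-dimethyl-3-prenyl-7-oxabicyclo[4.1.0]heptan-2-ol (from 10, carbinol epimers) | CC(C)=CC[C@@]1(C)C(O)[C@H]2O[C@H]2C[C@@H]1C
F4 | step 5 | O-(3,4-dimethyl-3-prenyl-7-oxabicyclo[4.1.0]heptan-2-yl) 1H-imidazole-1-carbothioate | CC(C)=CC[C@@]1(C)C(OC(=S)n2ccnc2)[C@H]2O[C@H]2C[C@@H]1C
F5 | step 14 | 8α,9α-bis(2-bromopropanoyloxy) ketal | C=C(C)[C@H]1C[C@@]2(C)[C@H](CC3(OCCO3)C[C@@H]2C)[C@H](OC(=O)C(C)Br)[C@@H]1OC(=O)C(C)Br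
F6 | step 14 | bis(triphenylphosphonium bromide) of F5 | C=C(C)[C@H]1C[C@@]2(C)[C@H](CC3(OCCO3)C[C@@H]2C)[C@H](OC(=O)C(C)[P+](c4ccccc4)(c4ccccc4)c4ccccc4)[C@@H]1OC(=O)C(C)[P+](c4ccccc4)(c4ccccc4)c4ccccc4.[Br-].[Br-]
F7 | step 14 | bis[2-(triphenylphosphoranylidene)propanoate] | C=C(C)[C@H]1C[C@@]2(C)[C@H](CC3(OCCO3)C[C@@H]2C)[C@H](OC(=O)C(C)=P(c4ccccc4)(c4ccccc4)c4ccccc4)[C@@H]1OC(=O)C(C)=P(c4ccccc4)(c4ccccc4)c4ccccc4
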